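**Retrosynthetic overview**
1. Last disconnection: the bond from C-3 of the furanone (tetronic acid) ring to C-1′ of the 4-hydroxyphenyl ring, made while that ring is still a cyclohexenone. Free tetronic acid 11 and the 4-oxocyclohex-2-enyl methyl carbonate 17 (already carrying the (R)-oxirane) are joined by Pd-allylation and dehydrogenated to the phenol in the same flask.
2. Enabling feature: C-3 is the central carbon of the acidic O=C–C=C–OH unit of the furanone ring (a soft carbon nucleophile) and sits para to the phenolic oxygen. The benzene ring C-1′–C-6′ is therefore the dehydro form of a 4-substituted cyclohex-2-enone: C-1′ is the π-allyl terminus, C-4′ the ketone, C-3′ its α′-carbon, which takes the side chain by enolate alkylation. The cyclisation-prone 2-(oxiranylmethyl)phenol exists only after the last bond change.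
3. 11: Z-exocyclic alkene by vinylogous aldol condensation of methyl tetronate with chroman aldehyde 4; the pyran ring of the chroman by isoprene annulation of resorcinol.
4. 17: α′-prenylation of 4-silyloxycyclohex-2-enone, Shi epoxidation (the only stereocentre), desilylation, carbonate formation.
5. Ring order: pyran (step 1); furanone bought intact (enters in step 4); oxirane (step 7); benzene ring of the hydroxyphenyl unit last, by aromatisation of the carried cyclohexenone (step 10).

Key step: step 10

Remark on stereochemistry: 12 is used as the racemate, so the ring stereocentres of 14–18 are mixtures and are written without descriptors; both are destroyed in step 10, and only the oxirane centre set in step 7 survives.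

Step 1
Reactants: 1 resorcinol; 2 isoprene
Product: 3 2,2-dimethylchroman-7-ol
Conditions: 1 (3 equiv), 85% H3PO4, xylene, 30–35 °C
Reagents that add atoms: none
Why: Acid-catalysed Friedel–Crafts prenylation at C-4 of resorcinol (para to one hydroxyl, not between the two) followed by Markovnikov addition of the neighbouring hydroxyl to the side-chain olefin closes the 2,2-dimethylpyran ring through the tertiary cation, and excess resorcinol should hold back a second annulation.

Step 2
Reactants: 3 2,2-dimethylchroman-7-ol
Product: 4 7-hydroxy-2,2-dimethylchroman-6-carbaldehyde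
Conditions: MgCl2, Et3N, (CH2O)n, MeCN, reflux; aq. HCl work-up
Reagents that add atoms: paraformaldehyde, C=O
Why: Magnesium phenoxide-directed ortho-formylation (Casiraghi–Skattebøl) is ortho-specific and should choose the open C-6 (para to the ring oxygen) over C-8, which lies between the two oxygens.

Step 3
Reactants: 4 7-hydroxy-2,2-dimethylchroman-6-carbaldehyde
Product: 5 7-(methoxymethoxy)-2,2-dimethylchroman-6-carbaldehyde
Conditions: MOMCl, iPr2NEt, CH2Cl2, 0 °C → rt
Reagents that add atoms: chloromethyl methyl ether (MOMCl), COCCl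
Why: Williamson-type O-alkylation to the acetal removes the acidic proton before the enolate step, and a MOM group cannot migrate to a neighbouring alkoxide as a silyl or acyl group could.

Step 4
Reactants: 5 7-(methoxymethoxy)-2,2-dimethylchroman-6-carbaldehyde; 6 4-methoxyfuran-2(5H)-one (methyl tetronate)
Product: 9 (5Z)-4-methoxy-5-{[7-(methoxymethoxy)-2,2-dimethylchroman-6-yl]methylidene}furan-2(5H)-one, via lithium aldolate 7 (not isolated), via mesylate 8 (not isolated)
Conditions: 6, LDA, THF, −78 °C; 5; MsCl, −78 → 0 °C; DBU, 0 °C → rt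
Reagents that add atoms: none
Why: Vinylogous aldol addition of the C-5 lithium dienolate of the tetronate to the aldehyde, O-mesylation and E1cB elimination (aldol condensation) should give the Z-alkene, the thermodynamic isomer with the aryl group on the side of the ring oxygen and away from the C-4 methoxy group.

Step 5
Reactants: 9 (5Z)-4-methoxy-5-{[7-(methoxymethoxy)-2,2-dimethylchroman-6-yl]methylidene}furan-2(5H)-one
Product: 11 (5Z)-4-hydroxy-5-[(7-hydroxy-2,2-dimethylchroman-6-yl)methylidene]furan-2(5H)-one, via phenol 10 (not isolated)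
Conditions: HCl (cat.), MeOH, 40 °C; evaporate; LiCl, DMF, 100 °C; dil. HCl work-up
Reagents that add atoms: none
Why: Acid-catalysed acetal exchange removes the MOM group while the formaldehyde equivalent is trapped and evaporated as dimethoxymethane (so it cannot condense with a free tetronic acid), and Krapcho-type SN2 demethylation of the vinylogous methyl ester by chloride then unmasks the 3-unsubstituted tetronic acid.

Step 6
Reactants: 12 4-[(tert-butyldimethylsilyl)oxy]cyclohex-2-en-1-one; 13 1-bromo-3-methylbut-2-ene (prenyl bromide)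
Product: 14 4-[(tert-butyldimethylsilyl)oxy]-6-(3-methylbut-2-en-1-yl)cyclohex-2-en-1-one
Conditions: LDA, THF, −78 °C; 13, DMPU, −78 → −30 °C
Reagents that add atoms: none
Why: Kinetic α′-deprotonation of the enone gives the cross-conjugated lithium dienolate, and its C-alkylation by the allylic bromide (enolate alkylation) places the side chain on the carbon next to the future phenolic carbon; the new ring stereocentre is of no consequence.

Step 7
Reactants: 14 4-[(tert-butyldimethylsilyl)oxy]-6-(3-methylbut-2-en-1-yl)cyclohex-2-en-1-one
Product: 15 4-[(tert-butyldimethylsilyl)oxy]-6-{[(2R)-3,3-dimethyloxiran-2-yl]methyl}cyclohex-2-en-1-one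
Conditions: D-fructose-derived Shi ketone (30 mol %), Oxone, K2CO3, Bu4NHSO4, MeCN–DMM/aq. borate–EDTA buffer (pH ≈ 10.5), 0 °C
Reagents that add atoms: potassium peroxymonosulfate (Oxone), [K+].[O-]S(=O)(=O)OO
Why: Shi asymmetric epoxidation: the electrophilic chiral dioxirane should attack the electron-rich trisubstituted olefin far faster than the electron-poor enone, and its spiro transition state delivers oxygen to the face of R–CH2–CH=CMe2 that gives the (R)-oxirane (catalyst control, the same sense as (R,R) for trans-olefins).

Step 8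
Reactants: 15 4-[(tert-butyldimethylsilyl)oxy]-6-{[(2R)-3,3-dimethyloxiran-2-yl]methyl}cyclohex-2-en-1-one
Product: 16 6-{[(2R)-3,3-dimethyloxiran-2-yl]methyl}-4-hydroxycyclohex-2-en-1-one
Conditions: TBAF, AcOH (1:1), THF, 0 °C → rt
Reagents that add atoms: none
Why: Fluoride cleaves the Si–O bond (silyl ether deprotection), and the acetic acid buffer keeps the medium close to neutral so that the oxirane and the γ-hydroxy enone survive.

Step 9
Reactants: 16 6-{[(2R)-3,3-dimethyloxiran-2-yl]methyl}-4-hydroxycyclohex-2-en-1-one
Product: 17 5-{[(2R)-3,3-dimethyloxiran-2-yl]methyl}-4-oxocyclohex-2-en-1-yl methyl carbonate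
Conditions: ClCO2Me, pyridine, DMAP (cat.), CH2Cl2, 0 °C
Reagents that add atoms: methyl chloroformate, COC(=O)Cl
Why: O-acylation of the secondary allylic alcohol gives the methyl carbonate, a leaving group that ionises with Pd(0) and supplies its own base (methoxide), so the coupling needs no added base.

Step 10
Reactants: 11 (5Z)-4-hydroxy-5-[(7-hydroxy-2,2-dimethylchroman-6-yl)methylidene]furan-2(5H)-one; 17 5-{[(2R)-3,3-dimethyloxiran-2-yl]methyl}-4-oxocyclohex-2-en-1-yl methyl carbonate
Product: 20 (5Z)-3-(3-{[(2R)-3,3-dimethyloxiran-2-yl]methyl}-4-hydroxyphenyl)-4-hydroxy-5-[(7-hydroxy-2,2-dimethylchroman-6-yl)methylidene]furan-2(5H)-one, via allylation product 18 (not isolated), via trienone tautomer 19 (not isolated)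
Conditions: Pd2(dba)3 (2.5 mol %), dppe (6 mol %), THF, 0 °C → rt, dark; then DDQ (1.2 equiv), 0 °C; pH 6 phosphate work-up
Reagents that add atoms: none
Why: Pd(0) ionises the allylic carbonate of 17 with loss of CO2, the methoxide set free deprotonates the tetronic acid of 11 (pKa ≈ 4), and the soft tetronate attacks through C-3 at the allyl terminus remote from the carbonyl to give 18; DDQ then takes hydride from the C-1′ methine of 18 (allylic and attached to the enol carbon), which gives trienone 19, the keto tautomer of the phenol, and two proton shifts aromatise it to 20. The closest known reaction types are the Tsuji–Trost C-allylation of highly acidic cyclic 1,3-dicarbonyl compounds (tetronic acids, 4-hydroxycoumarins), the γ-substitution of γ-acyloxy enones, and the quinone dehydrogenation of 4-substituted cyclohex-2-enones to phenols. No ring is closed: the six-membered carbocycle arrives as a cyclohexenone and is only aromatised here. No lasting stereocentre is formed: the C-1′ centre made in the allylation and the ring centre next to the ketone are both erased, the oxirane centre set in step 7 is not touched and the Z-alkene takes no part. The step needs C- over O-allylation and tetronate over the chroman phenol (only one equivalent of base is formed and it goes to the strongest acid, while O-allyl products re-ionise under Pd(0)), attack γ to the carbonyl (keeps the enone conjugated), substitution before β-hydride elimination (stoichiometric soft nucleophile), and oxidation at C-1′ before the chroman benzylic CH2 (the enol-activated methine is the best hydride donor towards one equivalent of DDQ at 0 °C). The medium stays close to neutral, so the free phenol next to the oxirane appears only after the last bond change.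

**Compound list**
1 | resorcinol (benzene-1,3-diol) | Oc1cccc(O)c1 | starting material
2 | isoprene (2-methylbuta-1,3-diene) | C=CC(C)=C | starting material
3 | 2,2-dimethylchroman-7-ol | CC1(C)CCc2ccc(O)cc2O1 | intermediate
4 | 7-hydroxy-2,2-dimethylchroman-6-carbaldehyde | CC1(C)CCc2cc(C=O)c(O)cc2O1 | intermediate
5 | 7-(methoxymethoxy)-2,2-dimethylchroman-6-carbaldehyde | CC1(C)CCc2cc(C=O)c(OCOC)cc2O1 | intermediate
6 | 4-methoxyfuran-2(5H)-one (methyl tetronate) | COC1=CC(=O)OC1 | starting material
7 | lithium (3-methoxy-5-oxo-2,5-dihydrofuran-2-yl)[7-(methoxymethoxy)-2,2-dimethylchroman-6-yl]methanolate, mixture of diastereomers | CC1(C)CCc2cc(C([O-])C3OC(=O)C=C3OC)c(OCOC)cc2O1.[Li+] | intermediate (not isolated)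
8 | (3-methoxy-5-oxo-2,5-dihydrofuran-2-yl)[7-(methoxymethoxy)-2,2-dimethylchroman-6-yl]methyl methanesulfonate, mixture of diastereomers | CC1(C)CCc2cc(C(OS(C)(=O)=O)C3OC(=O)C=C3OC)c(OCOC)cc2O1 | intermediate (not isolated)
9 | (5Z)-4-methoxy-5-{[7-(methoxymethoxy)-2,2-dimethylchroman-6-yl]methylidene}furan-2(5H)-one | CC1(C)CCc2cc(/C=C3\OC(=O)C=C3OC)c(OCOC)cc2O1 | intermediate
10 | (5Z)-5-[(7-hydroxy-2,2-dimethylchroman-6-yl)methylidene]-4-methoxyfuran-2(5H)-one | CC1(C)CCc2cc(/C=C3\OC(=O)C=C3OC)c(O)cc2O1 | intermediate (not isolated)
11 | (5Z)-4-hydroxy-5-[(7-hydroxy-2,2-dimethylchroman-6-yl)methylidene]furan-2(5H)-one | CC1(C)CCc2cc(/C=C3\OC(=O)C=C3O)c(O)cc2O1 | intermediate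
12 | 4-[(tert-butyldimethylsilyl)oxy]cyclohex-2-en-1-one, racemic | O=C1C=CC(O[Si](C)(C)C(C)(C)C)CC1 | starting material
13 | 1-bromo-3-methylbut-2-ene (prenyl bromide) | CC(C)=CCBr | starting material
14 | 4-[(tert-butyldimethylsilyl)oxy]-6-(3-methylbut-2-en-1-yl)cyclohex-2-en-1-one, ring diastereomers | O=C1C=CC(O[Si](C)(C)C(C)(C)C)CC1CC=C(C)C | intermediate
15 | 4-[(tert-butyldimethylsilyl)oxy]-6-{[(2R)-3,3-dimethyloxiran-2-yl]methyl}cyclohex-2-en-1-one, ring diastereomers | O=C1C=CC(O[Si](C)(C)C(C)(C)C)CC1C[C@H]1OC1(C)C | intermediate
16 | 6-{[(2R)-3,3-dimethyloxiran-2-yl]methyl}-4-hydroxycyclohex-2-en-1-one, ring diastereomers | O=C1C=CC(O)CC1C[C@H]1OC1(C)C | intermediate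
17 | 5-{[(2R)-3,3-dimethyloxiran-2-yl]methyl}-4-oxocyclohex-2-en-1-yl methyl carbonate, ring diastereomers | COC(=O)OC1C=CC(=O)C(C[C@H]2OC2(C)C)C1 | intermediate
18 | (5Z)-3-(5-{[(2R)-3,3-dimethyloxiran-2-yl]methyl}-4-oxocyclohex-2-en-1-yl)-4-hydroxy-5-[(7-hydroxy-2,2-dimethylchroman-6-yl)methylidene]furan-2(5H)-one, ring diastereomers | CC1(C)CCc2cc(/C=C3\OC(=O)C(C4C=CC(=O)C(C[C@H]5OC5(C)C)C4)=C3O)c(O)cc2O1 | intermediate (not isolated)
19 | (5Z)-3-(5-{[(2R)-3,3-dimethyloxiran-2-yl]methyl}-4-oxocyclohex-2-en-1-ylidene)-5-[(7-hydroxy-2,2-dimethylchroman-6-yl)methylidene]furan-2,4(3H,5H)-dione | CC1(C)CCc2cc(/C=C3\OC(=O)C(=C4C=CC(=O)C(C[C@H]5OC5(C)C)C4)C3=O)c(O)cc2O1 | intermediate (not isolated)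
20 | (5Z)-3-(3-{[(2R)-3,3-dimethyloxiran-2-yl]methyl}-4-hydroxyphenyl)-4-hydroxy-5-[(7-hydroxy-2,2-dimethylchroman-6-yl)methylidene]furan-2(5H)-one (CNP0153425.1) | CC1(C)CCc2cc(/C=C3\OC(=O)C(c4ccc(O)c(C[C@H]5OC5(C)C)c4)=C3O)c(O)cc2O1 | target

**Step count and risks**
Total: 10 steps. Longest linear sequence: 6 steps (steps 1–5, then step 10); the second branch is steps 6–9.

Step 10 (key step). What may go wrong:
- the π-allyl intermediate may lose a β-hydrogen before the tetronate captures it;
- the tetronate may be allylated twice;
- the enol of 18 may add reversibly to its own enone (oxa-Michael closure to a fused dihydrofuran) before it is oxidised;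
- the quinone may also attack the chroman benzylic position;
- the freshly unmasked phenol may open the neighbouring oxirane under the acidity of the tetronic acid and of the spent oxidant.

Fallback, setting out from 11 and returning at 20: the bond is made by palladium-catalysed α-arylation of the cyclic 1,3-dicarbonyl with an aryl bromide instead of by allylic alkylation. 4-Bromophenol is C-prenylated ortho to oxygen as its sodium salt with 13 in toluene to give 4-bromo-2-(3-methylbut-2-en-1-yl)phenol F1. Silylation (TBSCl, imidazole, DMF) gives [4-bromo-2-(3-methylbut-2-en-1-yl)phenoxy](tert-butyl)dimethylsilane F2, and epoxidation under the Shi conditions of step 7 gives (4-bromo-2-{[(2R)-3,3-dimethyloxiran-2-yl]methyl}phenoxy)(tert-butyl)dimethylsilane F3. Coupling of 11 with F3 (Pd(OAc)2, tBuXPhos, K3PO4, dioxane, 80 °C) should give the silyl ether of the target, (5Z)-3-(4-[(tert-butyldimethylsilyl)oxy]-3-{[(2R)-3,3-dimethyloxiran-2-yl]methyl}phenyl)-4-hydroxy-5-[(7-hydroxy-2,2-dimethylchroman-6-yl)methylidene]furan-2(5H)-one F4. Buffered fluoride (TBAF/AcOH, THF, 0 °C) then releases 20.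

Step 7 (Shi epoxidation). What may go wrong: unselective background epoxidation by a dioxirane formed from the substrate's own ketone, or slow oxidation of the enone, would erode enantiomeric purity or yield, and the catalyst-controlled facial selectivity may fall short of what a single enantiomer demands.

Fallback, setting out from 12 and returning at 15: the stereocentre is taken from a Sharpless asymmetric epoxidation. 3-Methylbut-2-en-1-ol is epoxidised with Ti(OiPr)4, D-(−)-diisopropyl tartrate and tBuOOH (4 Å sieves, CH2Cl2, −20 °C) to [(2R)-3,3-dimethyloxiran-2-yl]methanol F5. Treatment with I2, PPh3 and imidazole (CH2Cl2, 0 °C) gives (2S)-2-(iodomethyl)-3,3-dimethyloxirane F6; the spatial arrangement is unchanged and only the descriptor changes with the CIP priorities. F6 then alkylates the lithium dienolate of 12 (LDA, THF–DMPU, −78 → −30 °C) to give 15 directly.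

Step 1 (chroman annulation). What may go wrong: alkylation between the two hydroxyl groups and a second annulation would divert material to the 5-hydroxy isomer and to bis-chromans.

Fallback, setting out from 1 and returning at 3: acylation and oxa-Michael closure replace the alkylation. Resorcinol and 3-methylbut-2-enoic acid in MeSO3H/P2O5 at 70 °C should give 7-hydroxy-2,2-dimethylchroman-4-one F7 (Friedel–Crafts acylation para to one hydroxyl, then ring closure). Its aryl ketone is reduced to the methylene (Et3SiH, TFA, 50 °C) to give 3.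

**Further compounds**
F1 | step 10 | 4-bromo-2-(3-methylbut-2-en-1-yl)phenol | CC(C)=CCc1cc(Br)ccc1O
F2 | step 10 | [4-bromo-2-(3-methylbut-2-en-1-yl)phenoxy](tert-butyl)dimethylsilane | CC(C)=CCc1cc(Br)ccc1O[Si](C)(C)C(C)(C)C
F3 | step 10 | (4-bromo-2-{[(2R)-3,3-dimethyloxiran-2-yl]methyl}phenoxy)(tert-butyl)dimethylsilane | CC(C)(C)[Si](C)(C)Oc1ccc(Br)cc1C[C@H]1OC1(C)C
F4 | step 10 | (5Z)-3-(4-[(tert-butyldimethylsilyl)oxy]-3-{[(2R)-3,3-dimethyloxiran-2-yl]methyl}phenyl)-4-hydroxy-5-[(7-hydroxy-2,2-dimethylchroman-6-yl)methylidene]furan-2(5H)-one | CC1(C)CCc2cc(/C=C3\OC(=O)C(c4ccc(O[Si](C)(C)C(C)(C)C)c(C[C@H]5OC5(C)C)c4)=C3O)c(O)cc2O1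
F5 | step 7 | [(2R)-3,3-dimethyloxiran-2-yl]methanol | OC[C@H]1OC1(C)C
F6 | step 7 | (2S)-2-(iodomethyl)-3,3-dimethyloxirane | IC[C@H]1OC1(C)C
F7 | step 1 | 7-hydroxy-2,2-dimethylchroman-4-one | CC1(C)CC(=O)c2ccc(O)cc2O1
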